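**Plan**
- Retrosynthetic cuts, in order: the ester C–O bond at O3; the aryl ether bond O1–C8a of ring C; C2–O1, traced back to a C2–B bond; then C2–C1' (ring B) and C2–C3 together; last C3–O3 and the C3–C4 link, back to a ring A benzylboronate.
- Enabling feature: C2 is a single CH carbon bonded only to C3, to C1' of ring B and to O1. It can therefore be supplied by LiCHCl2 as a carbenoid carbon placed between a C3 boronate and an aryl Grignard reagent, with boron standing in for O1.
- Forward order: ring A benzylboronate (C4) → C3 by a first homologation with allyl oxide → C2 and ring B by the second homologation → C–B to C–OH → ring C closed last by O1–C8a coupling (the only ring formed) → O3 freed, esterified, debenzylated.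
- Stereochemistry: C3 and C2 both come from the (S,S)-1,2-dicyclohexylethanediol on boron in two successive homologations, each chloride being displaced with inversion. Oxidation and ring closure retain, giving (2R,3R).

Key step: step 7

Assumption on the sense of induction: boronic esters of the (S,S)-diol are taken to give the α-chloro boronate in which Cl, the migrated carbon and B run clockwise with H to the rear (the sense known for (S,S)-diols of this C2-symmetric class); all descriptors below follow from this.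
Remark on O3: it is carried as an allyl ether, because a quinone oxidant of the kind needed for a p-methoxybenzyl ether would also attack the C4 methylene beside the trialkoxy ring A of the benzylated flavan.
Compounds 1, 5, 9, 12 and 20 are taken as commercial.

**Route**

Step 1
Reactants: 1 1-bromo-3,5-bis(benzyloxy)benzene
Product: 2 2-bromo-4,6-bis(benzyloxy)benzaldehyde
Conditions: POCl3, DMF, 0 → 90 °C; aq. NaOAc
Reagents that add atoms: N,N-dimethylformamide CN(C)C=O; water O
Why: Vilsmeier–Haack formylation should attack the position para to one benzyloxy group and ortho to the other (between Br and OBn), the site between the two ethers being more crowded, as is usual for 1-bromo-3,5-dialkoxybenzenes; the minor symmetric aldehyde is removed by crystallisation.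

Step 2
Reactants: 2 2-bromo-4,6-bis(benzyloxy)benzaldehyde
Product: 3 [2-bromo-4,6-bis(benzyloxy)phenyl]methanol
Conditions: NaBH4, THF/MeOH, 0 °C
Reagents that add atoms: none
Why: Borohydride reduction of an aryl aldehyde leaves the aryl bromide and the benzyl ethers untouched.

Step 3
Reactants: 3 [2-bromo-4,6-bis(benzyloxy)phenyl]methanol
Product: 4 2-bromo-4,6-bis(benzyloxy)benzyl bromide
Conditions: PBr3, Et2O, 0 °C
Reagents that add atoms: phosphorus tribromide BrP(Br)Br
Why: Bromination of a benzylic alcohol with PBr3 through its phosphite ester (SN2 by bromide) is fast at 0 °C for this electron-rich substrate, and the labile bromide is used at once.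

Step 4
Reactants: 4 2-bromo-4,6-bis(benzyloxy)benzyl bromide; 5 (S,S)-1,2-dicyclohexylethane-1,2-diol
Product: 8 (4S,5S)-2-[2-bromo-4,6-bis(benzyloxy)benzyl]-4,5-dicyclohexyl-1,3,2-dioxaborolane, via the benzylic Grignard reagent 6 (not isolated), via the free benzylboronic acid 7 (not isolated)
Conditions: Mg, Et2O, 0 °C (slow addition, dilute); B(OMe)3, −78 °C → rt; aq. NH4Cl; then 5, MgSO4, Et2O, rt
Reagents that add atoms: trimethyl borate COB(OC)OC
Why: Grignard formation at the benzylic C–Br bond is much faster than insertion into the electron-rich aryl C–Br bond (the behaviour of 2-bromobenzyl bromide), Grignard borylation with excess B(OMe)3 at −78 °C stops at the boronate, and condensation of the boronic acid with the diol is driven by MgSO4.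

Step 5
Reactants: 8 (4S,5S)-2-[2-bromo-4,6-bis(benzyloxy)benzyl]-4,5-dicyclohexyl-1,3,2-dioxaborolane; 9 allyl alcohol
Product: 11 (4S,5S)-2-{(1S)-1-(allyloxy)-2-[2-bromo-4,6-bis(benzyloxy)phenyl]ethyl}-4,5-dicyclohexyl-1,3,2-dioxaborolane, via the (1R)-α-chloro boronate 10 (not isolated)
Conditions: CH2Cl2, n-BuLi, THF, −100 °C; 8; ZnCl2, −100 °C → rt; solvent exchange to THF/DMSO; LiOCH2CH=CH2 (from 9 and n-BuLi), rt
Reagents that add atoms: dichloromethane ClCCl
Why: Matteson homologation: preformed LiCHCl2 adds to boron, ZnCl2-assisted 1,2-migration of the benzyl group under control of the (S,S)-diol should give the (1R)-chloride 10, and lithium allyl oxide displaces chloride through a second ate complex with inversion, so the future C3 is set as (1S) with its oxygen already masked as an ether removable without an oxidant.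

Step 6
Reactants: 12 4-bromo-1,2-bis(benzyloxy)benzene
Product: 13 [3,4-bis(benzyloxy)phenyl]magnesium bromide
Conditions: Mg (I2-activated), THF, 40–60 °C; solution titrated and used directly
Reagents that add atoms: magnesium [Mg]
Why: Grignard reagent formation by direct magnesium insertion into an aryl bromide tolerates the two benzyl ethers.

Step 7
Reactants: 11 (4S,5S)-2-{(1S)-1-(allyloxy)-2-[2-bromo-4,6-bis(benzyloxy)phenyl]ethyl}-4,5-dicyclohexyl-1,3,2-dioxaborolane; 13 [3,4-bis(benzyloxy)phenyl]magnesium bromide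
Product: 15 (4S,5S)-2-{(1R,2R)-2-(allyloxy)-1-[3,4-bis(benzyloxy)phenyl]-3-[2-bromo-4,6-bis(benzyloxy)phenyl]propyl}-4,5-dicyclohexyl-1,3,2-dioxaborolane, via the (1R,2R)-α-chloro-β-allyloxy boronate 14 (not isolated)
Conditions: CH2Cl2, n-BuLi, THF, −100 °C; 11; ZnCl2, −100 °C → rt; solvent exchange to pentane, salts filtered off; then 13, THF, −78 °C → rt
Reagents that add atoms: dichloromethane ClCCl
Why: LiCHCl2 adds to boron of 11 to give an ate complex, ZnCl2 assists 1,2-migration of C3 from boron to the carbenoid carbon with loss of one chloride (C2–C3 formed, C3 retained) to give 14, and the aryl Grignard reagent 13 then forms a second ate complex whose aryl group shifts to C2 with inversion and expels the second chloride (C2–C1' formed). This is the Matteson homologation of a C2-symmetric diol boronic ester followed by Grignard displacement, the sequence used for chains of adjacent oxygen- and carbon-substituted stereocentres. No ring is closed in this step. The new C2 centre is controlled by the (S,S)-diol, which decides which chloride leaves in the first migration (1R in 14), and by the stereospecific inversion in the second (1R in 15), while C3 only migrates and keeps its configuration, so the (1R,2R) pair maps onto the cis C2/C3 relationship. The step needs attack at boron and not at the aryl bromide, and an α-chloride that does not epimerise: LiCHCl2 is preformed at −100 °C so that no n-BuLi meets the C–Br bond, ZnCl2 binds free chloride, and the allyloxy group on C3 is too poor a leaving group to be eliminated from the ate complexes.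

Step 8
Reactants: 15 (4S,5S)-2-{(1R,2R)-2-(allyloxy)-1-[3,4-bis(benzyloxy)phenyl]-3-[2-bromo-4,6-bis(benzyloxy)phenyl]propyl}-4,5-dicyclohexyl-1,3,2-dioxaborolane
Product: 16 (1R,2R)-2-(allyloxy)-1-[3,4-bis(benzyloxy)phenyl]-3-[2-bromo-4,6-bis(benzyloxy)phenyl]propan-1-ol
Conditions: 30% H2O2, 2 M NaOH, THF, 0 °C → rt
Reagents that add atoms: hydrogen peroxide OO
Why: Oxidation of the secondary benzylic boronic ester with alkaline hydrogen peroxide proceeds by hydroperoxide addition to boron and 1,2-shift of C2 from boron to oxygen with retention, so the (1R) C–B bond becomes the (1R) C–O bond destined to be C2–O1, while the aryl bromide, allyl ether and benzyl ethers are inert.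

Step 9
Reactants: 16 (1R,2R)-2-(allyloxy)-1-[3,4-bis(benzyloxy)phenyl]-3-[2-bromo-4,6-bis(benzyloxy)phenyl]propan-1-ol
Product: 17 (2R,3R)-3-(allyloxy)-5,7-bis(benzyloxy)-2-[3,4-bis(benzyloxy)phenyl]chroman
Conditions: CuI (cat.), 3,4,7,8-tetramethyl-1,10-phenanthroline, Cs2CO3, toluene, 110 °C
Reagents that add atoms: none
Why: Intramolecular Ullmann-type etherification (copper-catalysed C–O coupling of an aliphatic alcohol with an aryl bromide) should close the six-membered ring C between the C2 alkoxide and C8a, and since only the O–H and C–Br bonds change, C2 and C3 keep their configuration.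

Step 10
Reactants: 17 (2R,3R)-3-(allyloxy)-5,7-bis(benzyloxy)-2-[3,4-bis(benzyloxy)phenyl]chroman
Product: 19 (2R,3R)-5,7-bis(benzyloxy)-2-[3,4-bis(benzyloxy)phenyl]chroman-3-ol, via the (E)-prop-1-enyl ether 18 (not isolated)
Conditions: [Ir(cod)(PMePh2)2]PF6 (cat., H2-activated, then degassed), THF, rt; then 1 M HCl, acetone/H2O, rt
Reagents that add atoms: none
Why: Iridium-hydride isomerisation of the allyl ether to the (E)-prop-1-enyl ether followed by mild acid hydrolysis of this enol ether is a deallylation that uses no oxidant and so spares the oxidation-prone C4 methylene.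

Step 11
Reactants: 19 (2R,3R)-5,7-bis(benzyloxy)-2-[3,4-bis(benzyloxy)phenyl]chroman-3-ol; 20 4-benzyloxybenzoic acid
Product: 21 (2R,3R)-5,7-bis(benzyloxy)-2-[3,4-bis(benzyloxy)phenyl]chroman-3-yl 4-(benzyloxy)benzoate
Conditions: EDC·HCl, DMAP, CH2Cl2, rt
Reagents that add atoms: none
Why: Steglich esterification transfers the carbodiimide-activated acid through DMAP to the hindered secondary C3 hydroxyl, whose C–O bond is not broken, so the (3R) configuration is kept.

Step 12
Reactants: 21 (2R,3R)-5,7-bis(benzyloxy)-2-[3,4-bis(benzyloxy)phenyl]chroman-3-yl 4-(benzyloxy)benzoate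
Product: 22 epicatechin 3-O-p-hydroxybenzoate
Conditions: H2 (1 atm), Pd(OH)2/C, THF/MeOH, rt
Reagents that add atoms: none
Why: Hydrogenolysis of the five O-benzyl ethers over Pd(OH)2/C at atmospheric pressure is the standard final step for benzylated flavan-3-ol esters and should leave the ester and the cyclic C2–O1 ether intact.

**Compound list**
1 | 1-bromo-3,5-bis(benzyloxy)benzene | Brc1cc(OCc2ccccc2)cc(OCc2ccccc2)c1 | starting material
2 | 2-bromo-4,6-bis(benzyloxy)benzaldehyde | O=Cc1c(Br)cc(OCc2ccccc2)cc1OCc1ccccc1 | intermediate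
3 | [2-bromo-4,6-bis(benzyloxy)phenyl]methanol | OCc1c(Br)cc(OCc2ccccc2)cc1OCc1ccccc1 | intermediate
4 | 2-bromo-4,6-bis(benzyloxy)benzyl bromide | BrCc1c(Br)cc(OCc2ccccc2)cc1OCc1ccccc1 | intermediate
5 | (S,S)-1,2-dicyclohexylethane-1,2-diol | O[C@@H](C1CCCCC1)[C@@H](O)C1CCCCC1 | starting material
6 | [2-bromo-4,6-bis(benzyloxy)benzyl]magnesium bromide | Br[Mg]Cc1c(Br)cc(OCc2ccccc2)cc1OCc1ccccc1 | intermediate
7 | [2-bromo-4,6-bis(benzyloxy)benzyl]boronic acid | OB(O)Cc1c(Br)cc(OCc2ccccc2)cc1OCc1ccccc1 | intermediate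
8 | (4S,5S)-2-[2-bromo-4,6-bis(benzyloxy)benzyl]-4,5-dicyclohexyl-1,3,2-dioxaborolane | Brc1cc(OCc2ccccc2)cc(OCc2ccccc2)c1CB1O[C@@H](C2CCCCC2)[C@H](C2CCCCC2)O1 | intermediate
9 | allyl alcohol (prop-2-en-1-ol) | C=CCO | starting material
10 | (4S,5S)-2-{(1R)-2-[2-bromo-4,6-bis(benzyloxy)phenyl]-1-chloroethyl}-4,5-dicyclohexyl-1,3,2-dioxaborolane | Cl[C@@H](Cc1c(Br)cc(OCc2ccccc2)cc1OCc1ccccc1)B1O[C@@H](C2CCCCC2)[C@H](C2CCCCC2)O1 | intermediate
11 | (4S,5S)-2-{(1S)-1-(allyloxy)-2-[2-bromo-4,6-bis(benzyloxy)phenyl]ethyl}-4,5-dicyclohexyl-1,3,2-dioxaborolane | C=CCO[C@H](Cc1c(Br)cc(OCc2ccccc2)cc1OCc1ccccc1)B1O[C@@H](C2CCCCC2)[C@H](C2CCCCC2)O1 | intermediate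
12 | 4-bromo-1,2-bis(benzyloxy)benzene | Brc1ccc(OCc2ccccc2)c(OCc2ccccc2)c1 | starting material
13 | [3,4-bis(benzyloxy)phenyl]magnesium bromide | Br[Mg]c1ccc(OCc2ccccc2)c(OCc2ccccc2)c1 | intermediate
14 | (4S,5S)-2-{(1R,2R)-2-(allyloxy)-3-[2-bromo-4,6-bis(benzyloxy)phenyl]-1-chloropropyl}-4,5-dicyclohexyl-1,3,2-dioxaborolane | C=CCO[C@H](Cc1c(Br)cc(OCc2ccccc2)cc1OCc1ccccc1)[C@H](Cl)B1O[C@@H](C2CCCCC2)[C@H](C2CCCCC2)O1 | intermediate
15 | (4S,5S)-2-{(1R,2R)-2-(allyloxy)-1-[3,4-bis(benzyloxy)phenyl]-3-[2-bromo-4,6-bis(benzyloxy)phenyl]propyl}-4,5-dicyclohexyl-1,3,2-dioxaborolane | C=CCO[C@H](Cc1c(Br)cc(OCc2ccccc2)cc1OCc1ccccc1)[C@@H](c1ccc(OCc2ccccc2)c(OCc2ccccc2)c1)B1O[C@@H](C2CCCCC2)[C@H](C2CCCCC2)O1 | intermediate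
16 | (1R,2R)-2-(allyloxy)-1-[3,4-bis(benzyloxy)phenyl]-3-[2-bromo-4,6-bis(benzyloxy)phenyl]propan-1-ol | C=CCO[C@H](Cc1c(Br)cc(OCc2ccccc2)cc1OCc1ccccc1)[C@H](O)c1ccc(OCc2ccccc2)c(OCc2ccccc2)c1 | intermediate
17 | (2R,3R)-3-(allyloxy)-5,7-bis(benzyloxy)-2-[3,4-bis(benzyloxy)phenyl]chroman | C=CCO[C@@H]1Cc2c(OCc3ccccc3)cc(OCc3ccccc3)cc2O[C@@H]1c1ccc(OCc2ccccc2)c(OCc2ccccc2)c1 | intermediate
18 | (2R,3R)-5,7-bis(benzyloxy)-2-[3,4-bis(benzyloxy)phenyl]-3-[(E)-prop-1-enyloxy]chroman | C/C=C/O[C@@H]1Cc2c(OCc3ccccc3)cc(OCc3ccccc3)cc2O[C@@H]1c1ccc(OCc2ccccc2)c(OCc2ccccc2)c1 | intermediate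
19 | (2R,3R)-5,7-bis(benzyloxy)-2-[3,4-bis(benzyloxy)phenyl]chroman-3-ol | O[C@@H]1Cc2c(OCc3ccccc3)cc(OCc3ccccc3)cc2O[C@@H]1c1ccc(OCc2ccccc2)c(OCc2ccccc2)c1 | intermediate
20 | 4-benzyloxybenzoic acid | O=C(O)c1ccc(OCc2ccccc2)cc1 | starting material
21 | (2R,3R)-5,7-bis(benzyloxy)-2-[3,4-bis(benzyloxy)phenyl]chroman-3-yl 4-(benzyloxy)benzoate | O=C(O[C@@H]1Cc2c(OCc3ccccc3)cc(OCc3ccccc3)cc2O[C@@H]1c1ccc(OCc2ccccc2)c(OCc2ccccc2)c1)c1ccc(OCc2ccccc2)cc1 | intermediate
22 | epicatechin 3-O-p-hydroxybenzoate, (2R,3R) | O=C(O[C@@H]1Cc2c(O)cc(O)cc2O[C@@H]1c1ccc(O)c(O)c1)c1ccc(O)cc1 | target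

**Count**
Total steps: 12. Longest linear sequence: 11 (steps 1–5 and 7–12, from 1 to 22); step 6 is a one-step side branch.

**Steps most likely to fail**

Step 7. Aryl migration in the second ate complex may be slow at the crowded α-chloro carbon next to the allyloxy-bearing C3. Chloride exchange could then scramble C2 before displacement, or the C3 alkoxide could be lost by β-elimination. The fallback changes the carbenoid and the leaving group. Setting out from 11, LiCHBr2 is generated in its presence (CH2Br2, LiN(i-Pr)2, THF, −78 °C, then ZnCl2). This should give the α-bromo boronate (4S,5S)-2-{(1R,2R)-2-(allyloxy)-1-bromo-3-[2-bromo-4,6-bis(benzyloxy)phenyl]propyl}-4,5-dicyclohexyl-1,3,2-dioxaborolane F1. After removal of salts it is treated with 13 at −78 to 0 °C, where the better leaving group should allow the aryl shift before epimerisation or elimination. The route is rejoined at 15.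

Step 9. Oxidative addition of the copper alkoxide to the electron-rich, ortho-substituted aryl bromide may be slow. Loss of bromine by reduction or oxidation of the benzylic alcohol to the ketone could then outrun ring closure. The fallback hands the C–O bond formation to palladium: from 16, Pd(OAc)2, 2-(di-tert-butylphosphino)-1,1'-binaphthyl, Cs2CO3, toluene, 80 °C. Zerovalent palladium inserts into the C–Br bond, and the bulky phosphine favours C–O reductive elimination from the arylpalladium alkoxide over β-hydride loss. This is the established palladium route from secondary alcohols to chromans with retention. It leads directly from 16 to 17 and no new compound arises (F0).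

Step 4. Wurtz-type homocoupling of 4 with its own Grignard reagent, or magnesium insertion into the aryl C–Br bond, may consume the material before borylation. The fallback replaces the carbanion by a boryl nucleophile. From 4, copper-catalysed boryl substitution (CuI, PPh3, LiOMe, B2pin2, DMF, rt) should give the pinacol ester 2-[2-bromo-4,6-bis(benzyloxy)benzyl]-4,4,5,5-tetramethyl-1,3,2-dioxaborolane F2. Diethanolamine in Et2O then precipitates 2-[2-bromo-4,6-bis(benzyloxy)benzyl]-1,3,6,2-dioxazaborocane F3. Shaking F3 with 1 M HCl and 5 in Et2O rejoins the route at 8.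

**Further compounds**
F1 | step 7 | (4S,5S)-2-{(1R,2R)-2-(allyloxy)-1-bromo-3-[2-bromo-4,6-bis(benzyloxy)phenyl]propyl}-4,5-dicyclohexyl-1,3,2-dioxaborolane | C=CCO[C@H](Cc1c(Br)cc(OCc2ccccc2)cc1OCc1ccccc1)[C@H](Br)B1O[C@@H](C2CCCCC2)[C@H](C2CCCCC2)O1
F0 | step 9 | none | none
F2 | step 4 | 2-[2-bromo-4,6-bis(benzyloxy)benzyl]-4,4,5,5-tetramethyl-1,3,2-dioxaborolane | CC1(C)OB(Cc2c(Br)cc(OCc3ccccc3)cc2OCc2ccccc2)OC1(C)C
F3 | step 4 | 2-[2-bromo-4,6-bis(benzyloxy)benzyl]-1,3,6,2-dioxazaborocane | Brc1cc(OCc2ccccc2)cc(OCc2ccccc2)c1C[B-]12OCC[NH+]1CCO2
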